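Fractions of the charge are the unit I read in: two runs' fractions at one time give an order.

common to all: free catalyst 0.50 mM
- summer: starting material 0.0050 M; second substrate 10 mM; reagent 9.5 mM; run made earlier
- noon: starting material 0.020 M; second substrate 10 mM; reagent 9.5 mM; run made earlier
- dawn: starting material 0.010 M; second substrate 10 mM; reagent 14 mM; run made earlier
- flask: starting material 0.010 M; second substrate 10.0 mM; reagent 9.50 mM

| run | time / h | target / % | starting material / % |
|---|---|---|---|
| summer | 0.417 | 7.8 | 87.9 |
| summer | 0.833 | 13.7 | 80.1 |
| summer | 1.33 | 19.3 | 71.4 |
| summer | 1.50 | 21.9 | 68.8 |
| summer | 2.00 | 26.9 | 62.6 |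
| summer | 2.50 | 30.7 | 56.6 |
| summer | 3.00 | 34.9 | 51.4 |
| noon | 0.250 | 4.3 | 88.0 |
| noon | 0.333 | 5.1 | 84.7 |
| noon | 0.500 | 6.8 | 78.9 |
| noon | 0.833 | 9.4 | 69.7 |
| noon | 1.33 | 13.3 | 59.2 |
| noon | 2.00 | 17.4 | 49.2 |
| noon | 3.00 | 21.4 | 38.0 |
| dawn | 0.250 | 5.7 | 89.7 |
| dawn | 0.833 | 15.0 | 74.2 |
| dawn | 1.33 | 21.5 | 63.9 |
| dawn | 2.00 | 28.8 | 52.4 |
| dawn | 3.00 | 37.2 | 40.2 |

(standard deviation of a reading: 0.3 percentage points)

1. apparent order in second substrate when 30% of the starting material are converted (percent change of the rate of making target for one percent more second substrate charged)
2. factor on the rate of making target when 30% of the starting material are converted if free catalyst is charged twice over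

- percentages count the starting material that a species holds: one self-condensation product counts as two
- the numbers in the tables scatter by 0.3 percentage points (one standard deviation)
- steps under discussion: second substrate + free catalyst <-> catalyst intermediate B; reagent + catalyst intermediate B -> free catalyst + second product; 2 starting material -> self-condensation product; starting material + free catalyst <-> catalyst intermediate A; reagent + catalyst intermediate A -> free catalyst + target
- no earlier run changes the charge of free catalyst; that part of a forecast is a guess
- no earlier run changes the charge of second substrate; that part of a forecast is a guess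

1. I assume that catalyst stands free, as catalyst intermediate A or as catalyst intermediate B, and that target is made as fast as starting material captures free catalyst. The order in starting material is then one minus A's share. The order in reagent is A's share plus B's share, if B does not fall back.

2. Summer and noon at 0.833 h give an order in starting material of 0.728. Dawn's starting material is the geometric middle of those runs, so dawn against that middle gives an order in reagent of 0.720.

3. Their sum minus one is the held share, the part of the catalyst standing as B: 0.448. My order in second substrate is minus this number. At the same concentrations, doubling the catalyst doubles each form, so my estimate of the factor is near 2.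

4. To test one number, I repeat this at 1.33 h and get 0.490 against 0.448, from the same runs.

5. The forecast gives an order of −0.4 and a factor of 1.85: “Second substrate should therefore hold part of the catalyst”.

6. The flask gives an order of −0.76 and a factor of 1.97; the order lies lower than the forecast's. My 0.448, read from the runs, is below the 63.2% of the catalyst charged standing as B in the flask at 0.250 h.

    second substrate + free catalyst ⇌ catalyst intermediate B (K = 1900 M⁻¹, k = 1430 M⁻¹ h⁻¹)
    reagent + catalyst intermediate B → free catalyst + second product (k = 357 M⁻¹ h⁻¹)
    2 starting material → self-condensation product (k = 8.54 M⁻¹ h⁻¹)
    starting material + free catalyst ⇌ catalyst intermediate A (K = 14600 M⁻¹, k = 1520 M⁻¹ h⁻¹)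
    reagent + catalyst intermediate A → free catalyst + target (k = 2220 M⁻¹ h⁻¹)

7. In the flask, free catalyst enters A 1.1 times as fast as B at the start (forward steps alone), but A's rate constant with reagent is 6.22 times B's. At 2.50 h the flask's B, its resting state, holds 71.6% of the catalyst charged, and A holds 11.9%.

All runs were generated by integration with constants of no real substance.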